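All runs were generated by integration for an exercise; scatter was added.

Friday's run reads as a straight line: product climbs 1.37 mM h⁻¹ from 3.00 h to 8.00 h, while the charge minus solid and product leaves a dissolved level of 10.4 mM.

| setting | Tuesday's | Friday's | south-east | south-west |
|---|---|---|---|---|
| solid substrate | 9.4 mM | 21 mM | 14 mM | 14 mM |
| reagent | 0.90 equiv (in portions, 2) | 0.90 equiv (in portions, 2) | 0.900 equiv | 0.900 equiv (in portions, 2) |
| initiator | 9.3 mol% | 9.3 mol% | 9.3 mol% | 9.3 mol% |
| temperature | 2 °C | 19 °C | −5 °C | 25 °C |
| remark | run made earlier; portions every 50 min | run made earlier; portions every 50 min | everything together at the start | the portions of reagent follow each other after 50 min, the first at the start |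
| time |  |  | 8.0 h | 8.0 h |

| run | time / h | product / % | solid substrate / % |
|---|---|---|---|
| Tuesday's | 3.00 | 3.5 | 0 |
| Tuesday's | 10.0 | 11.4 | 0 |
| Tuesday's | 15.0 | 16.2 | 1.1 |
| Tuesday's | 25.0 | 26.4 | 1.0 |
| Friday's | 1.00 | 2.4 | 67.9 |
| Friday's | 3.00 | 14.8 | 40.6 |
| Friday's | 5.00 | 28.2 | 23.9 |
| Friday's | 8.00 | 47.5 | 3.0 |

(standard deviation of a reading: 0.5 percentage points)

- percentages count the solid substrate that a species holds: one ended chains A counts as two
- solid, in amounts per volume of the solution: solid substrate
- steps under discussion: initiator -> 2 initiating radical; starting material + initiating radical -> capped initiator + first chain carrier; reagent + first chain carrier <-> product + second chain carrier; starting material + second chain carrier -> released group + first chain carrier; 2 first chain carrier -> ended chains A; 2 second chain carrier -> ended chains B; solid substrate <-> starting material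
- at the start none of the solid substrate is in solution
- what has only dissolved of solid substrate counts as not reacted

1. the flask that ends with the higher amount of product, in percent of the solid substrate charged, or "neither" when 2 percentage points or less lies between them (south-east / south-west / neither)
2. final product, as a percentage of the solid substrate charged, in south-east
3. final product, as a percentage of the solid substrate charged, in south-west

Friday's first hour, with 6.24 mM dissolved, gives an approach to that level of 0.916 h⁻¹, so a lag of 1.09 h. Dividing the slope by the level gives a pseudo-first-order constant of 0.132 h⁻¹, and Tuesday's flask, whose charge lies below that level and whose solid reads 1.0% at its last reading, gives 0.0123 h⁻¹ from the logarithm of what is unreacted. Taking the constant to go with the square root of [initiator], as chains ending in pairs suggest, the two runs give an activation energy of 77.5 kJ mol⁻¹, and so 0.205 h⁻¹ for south-west and 0.00621 h⁻¹ for south-east.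

The first chemist extends Friday's line: with [starting material] held at the level, south-west reaches 105%, which is more than the 0.900 equiv of reagent allows, so it stops at that cap. The second objects that the level lasts only until the solid-out time, the lag plus the excess of the charge over the level divided by the rate at the level, 2.78 h in south-west. After that time [starting material] falls as the level times exp(−k(t − solid-out time)), which gives 74.5%. In south-east the solid-out time is 57.0 h, later than the end of the run, so both chemists take the line, 3.18%. Both carry Friday's level and lag over to the other temperatures unchanged, as an assumption, and I side with the second.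

The forecast names south-west, with 3% in south-east and, “Allowing for the dissolution lag and reagent depletion”, 70% in south-west, a figure lower than mine.

The simulation gives 3.48% in south-east and 75.5% in south-west, so south-west ends higher.

    initiator → 2 initiating radical (k = 1.70 × 10⁻⁵ s⁻¹, Ea = 93.0 kJ mol⁻¹)
    starting material + initiating radical → capped initiator + first chain carrier (k = 46000 M⁻¹ s⁻¹, Ea = 21.0 kJ mol⁻¹)
    reagent + first chain carrier ⇌ product + second chain carrier (K = 3.00, k = 5300 M⁻¹ s⁻¹, Ea = 25.0 kJ mol⁻¹, ΔH = 5.00 kJ mol⁻¹)
    starting material + second chain carrier → released group + first chain carrier (k = 2700 M⁻¹ s⁻¹, Ea = 41.0 kJ mol⁻¹)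
    2 first chain carrier → ended chains A (k = 1.00 × 10⁶ M⁻¹ s⁻¹, Ea = 25.0 kJ mol⁻¹)
    2 second chain carrier → ended chains B (k = 4.10 × 10⁷ M⁻¹ s⁻¹, Ea = 13.0 kJ mol⁻¹)
    solid substrate ⇌ starting material, rate k7*(cs7 - [starting material]) while solid is left; crystals form when [starting material] > cs7 (solubility = 12.0 mM, k = 2.20 × 10⁻⁴ s⁻¹)
    (constants at 25 °C)

South-west followed the curve: its solid stood at 24.0% after 2.00 h and 0% after 4.00 h, either side of 2.78 h. The first chemist's line belongs to flasks with solid still standing, as Friday's with 3.0% and south-east with 11.6% at 8.00 h. Neither flask is at rest then. South-west still holds 16% of its reagent, and by 80.0 h it reaches 89.9% with 0.107% left, reagent being the limiting reagent. South-east's reckoned solid-out time comes before 80.0 h, and at that time, with its solid at 0%, the curve gives 35.6% and the flask 36.5%.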